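The target is the 3,7,4'-tris(hydrogen sulfate) of geraldol; the real work is ring C. The feature exploited is the O1–C2(aryl)=C3(OH)–C4(=O) array of this pyranone: it is the hydrolytic ring-expansion product of an aurone dibromide, so the route rests on disconnecting O1–C2 back to a benzofuran-3-one. In one operation hydroxide places O3 on the brominated furanone carbon, the five-membered ring opens, and the ring A phenoxide recloses on the benzylic bromide to give ring C with its 3-OH. The precursor is the dibromide of the aurone from 6-hydroxybenzofuran-3(2H)-one and vanillin, both phenols masked as tosylates, which carry no acidic α-hydrogens and deactivate rings A and B toward bromine.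

Key step: step 4

Assumption: the target is taken as the free tris(hydrogen sulfate) as drawn; aryl hydrogen sulfates are acid-labile, so the last operation is run cold and the product is kept as a freeze-dried solid.

Step 1
Reactants: 1 6-hydroxybenzofuran-3(2H)-one; 2 vanillin
Product: 3 (Z)-6-hydroxy-2-(4-hydroxy-3-methoxybenzylidene)benzofuran-3(2H)-one
Conditions: conc. HCl (cat.), AcOH, rt
Reagents that add atoms: none
Why: Acid-catalysed aldol condensation of the active C2 methylene with the aldehyde, made irreversible by conjugated dehydration; the Z alkene (aryl cis to O1) is the thermodynamic isomer and should be the one that crystallises.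

Step 2
Reactants: 3 (Z)-6-hydroxy-2-(4-hydroxy-3-methoxybenzylidene)benzofuran-3(2H)-one
Product: 4 (Z)-2-[3-methoxy-4-(tosyloxy)benzylidene]-6-(tosyloxy)benzofuran-3(2H)-one
Conditions: TsCl (2.4 equiv), K2CO3, acetone, reflux
Reagents that add atoms: p-toluenesulfonyl chloride, Cc1ccc(S(=O)(=O)Cl)cc1
Why: O-sulfonylation of both phenoxides, the only nucleophilic sites; arenesulfonates are chosen because they have no α-hydrogen (no sulfene-type cleavage in the later hydroxide step) and make both rings poor substrates for bromine.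

Step 3
Reactants: 4 (Z)-2-[3-methoxy-4-(tosyloxy)benzylidene]-6-(tosyloxy)benzofuran-3(2H)-one
Product: 5 2-bromo-2-{bromo[3-methoxy-4-(tosyloxy)phenyl]methyl}-6-(tosyloxy)benzofuran-3(2H)-one
Conditions: Br2 (1.05 equiv), CH2Cl2, 0 °C → rt, dark
Reagents that add atoms: bromine, BrBr
Why: Electrophilic addition of bromine across the exocyclic enol-ether alkene, favoured over ring substitution by the two sulfonyloxy groups; the two new stereocentres arise racemic (anti addition expected), and their configuration is not relied on because both are erased in step 4.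

Step 4
Reactants: 5 2-bromo-2-{bromo[3-methoxy-4-(tosyloxy)phenyl]methyl}-6-(tosyloxy)benzofuran-3(2H)-one
Product: 9 3-hydroxy-2-[3-methoxy-4-(tosyloxy)phenyl]-7-(tosyloxy)-4H-chromen-4-one, via bromohydrin hemiketal 6 (not isolated), via ring-opened bromo diketone 7 (not isolated), via chromane-3,4-dione 8 (not isolated)
Conditions: KOH (0.5 M aq, 3.5 equiv), THF, 0 °C → rt; then 1 M HCl
Reagents that add atoms: potassium hydroxide (supplies O3), [K+].[OH-]
Why: The tertiary α-bromo ether carbon of 5 (benzofuranone C2, the later C3 of ring C) is substituted by hydroxide to give hemiketal 6, which collapses to the ring A phenoxide and 1,2-diketone 7; the phenoxide then displaces the secondary benzylic bromide to form O1–C2, and dione 8 enolises to the flavonol, held in the flask as its potassium enolate. The closest known reaction is the Auwers flavonol synthesis from aurone dibromides and alkali. Ring C closes in a 6-exo-tet O-alkylation, the only accessible closure because the second leaving group sits on the benzylic carbon. No stereocentre is created, and both stereocentres of 5 are erased when C2 and C3 of ring C become sp2. The step needs substitution at the bromo-ketal carbon to outrun loss of HBr to an α-bromoaurone and to outrun sulfonate cleavage: the 6-sulfonyloxy group is no π-donor, so the ketone and the bromo-ketal carbon stay electrophilic and the departing 2-acylphenoxide is a good leaving group, while the 4'-sulfonyloxy group keeps the benzylic bromide from ionising toward a quinone-methide-type cation. The alcohol-free medium leaves hydroxide as the only oxygen nucleophile, so no mixed ketal can form at the bromo-ketal carbon and the tosylates are not transesterified.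

Step 5
Reactants: 9 3-hydroxy-2-[3-methoxy-4-(tosyloxy)phenyl]-7-(tosyloxy)-4H-chromen-4-one
Product: 10 3,7-dihydroxy-2-(4-hydroxy-3-methoxyphenyl)-4H-chromen-4-one (geraldol)
Conditions: KOH (2 M aq), 1,4-dioxane, 70 °C, N2 (degassed); then HCl to pH 3
Reagents that add atoms: none
Why: Alkaline hydrolysis of the aryl sulfonates by hydroxide attack at sulfur, eased because both leaving groups are phenoxides conjugated to the C4 carbonyl; the alcohol-free, oxygen-free medium avoids O-alkylation by an alkyl tosylate and oxidative fission of the flavonolate.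

Step 6
Reactants: 10 3,7-dihydroxy-2-(4-hydroxy-3-methoxyphenyl)-4H-chromen-4-one (geraldol)
Product: 12 geraldol 3,7,4'-tris(hydrogen sulfate) (target), via tris(pyridinium) trisulfate 11 (not isolated)
Conditions: SO3·pyridine (15 equiv), pyridine, 60 °C; Sephadex LH-20 (MeOH–H2O); Dowex 50W (H+ form), H2O, 0 °C; freeze-drying
Reagents that add atoms: sulfur trioxide–pyridine complex, O=S(=O)([O-])[n+]1ccccc1
Why: O-sulfation by SO3 transfer from the amine complex to the two phenols and the enolic 3-OH (excess reagent and warming should carry the hydrogen-bonded 3-OH to completion), followed by exchange of pyridinium for protons on a sulfonic acid resin.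

Compound list
1 | 6-hydroxybenzofuran-3(2H)-one | O=C1COc2cc(O)ccc21 | starting material
2 | vanillin (4-hydroxy-3-methoxybenzaldehyde) | COc1cc(C=O)ccc1O | starting material
3 | (Z)-6-hydroxy-2-(4-hydroxy-3-methoxybenzylidene)benzofuran-3(2H)-one | COc1cc(/C=C2\Oc3cc(O)ccc3C2=O)ccc1O | intermediate
4 | (Z)-2-[3-methoxy-4-(tosyloxy)benzylidene]-6-(tosyloxy)benzofuran-3(2H)-one | COc1cc(/C=C2\Oc3cc(OS(=O)(=O)c4ccc(C)cc4)ccc3C2=O)ccc1OS(=O)(=O)c1ccc(C)cc1 | intermediate
5 | 2-bromo-2-{bromo[3-methoxy-4-(tosyloxy)phenyl]methyl}-6-(tosyloxy)benzofuran-3(2H)-one, racemic, relative configuration not relied on | COc1cc(C(Br)C2(Br)Oc3cc(OS(=O)(=O)c4ccc(C)cc4)ccc3C2=O)ccc1OS(=O)(=O)c1ccc(C)cc1 | intermediate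
6 | 2-{bromo[3-methoxy-4-(tosyloxy)phenyl]methyl}-2-hydroxy-6-(tosyloxy)benzofuran-3(2H)-one (bromohydrin hemiketal, racemic) | COc1cc(C(Br)C2(O)Oc3cc(OS(=O)(=O)c4ccc(C)cc4)ccc3C2=O)ccc1OS(=O)(=O)c1ccc(C)cc1 | intermediate
7 | 3-bromo-1-[2-hydroxy-4-(tosyloxy)phenyl]-3-[3-methoxy-4-(tosyloxy)phenyl]propane-1,2-dione (present as its phenoxide, racemic) | COc1cc(C(Br)C(=O)C(=O)c2ccc(OS(=O)(=O)c3ccc(C)cc3)cc2O)ccc1OS(=O)(=O)c1ccc(C)cc1 | intermediate
8 | 2-[3-methoxy-4-(tosyloxy)phenyl]-7-(tosyloxy)chromane-3,4-dione (racemic) | COc1cc(C2Oc3cc(OS(=O)(=O)c4ccc(C)cc4)ccc3C(=O)C2=O)ccc1OS(=O)(=O)c1ccc(C)cc1 | intermediate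
9 | 3-hydroxy-2-[3-methoxy-4-(tosyloxy)phenyl]-7-(tosyloxy)-4H-chromen-4-one | COc1cc(-c2oc3cc(OS(=O)(=O)c4ccc(C)cc4)ccc3c(=O)c2O)ccc1OS(=O)(=O)c1ccc(C)cc1 | intermediate
10 | 3,7-dihydroxy-2-(4-hydroxy-3-methoxyphenyl)-4H-chromen-4-one (geraldol) | COc1cc(-c2oc3cc(O)ccc3c(=O)c2O)ccc1O | intermediate
11 | tris(pyridinium) salt of geraldol 3,7,4'-tris-O-sulfate | COc1cc(-c2oc3cc(OS(=O)(=O)[O-])ccc3c(=O)c2OS(=O)(=O)[O-])ccc1OS(=O)(=O)[O-].c1cc[nH+]cc1.c1cc[nH+]cc1.c1cc[nH+]cc1 | intermediate
12 | geraldol 3,7,4'-tris(hydrogen sulfate) | COc1cc(-c2oc3cc(OS(=O)(=O)O)ccc3c(=O)c2OS(=O)(=O)O)ccc1OS(=O)(=O)O | target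

Total step count: 6
Longest linear sequence: 6 steps (1 → 3 → 4 → 5 → 9 → 10 → 12)

Steps most likely to fail

1. Step 4. What may go wrong: loss of HBr from the dibromide to an α-bromoaurone, which would go on to a 2-aroylbenzofuranone; halophilic return to the aurone; or sulfonate cleavage ahead of ring expansion, which would put a donor phenoxide on ring A and stall the rearrangement. Fallback: the flavonol would be built by an Algar–Flynn–Oyamada oxidation instead, setting out from vanillin 2 and coming back at geraldol 10. Vanillin 2 would be O-benzylated (BnBr, K2CO3, DMF) to 4-(benzyloxy)-3-methoxybenzaldehyde F1. This would be condensed under Claisen–Schmidt conditions (KOH, EtOH, rt) with purchased 1-[4-(benzyloxy)-2-hydroxyphenyl]ethanone (CC(=O)c1ccc(OCc2ccccc2)cc1O) to (E)-1-[4-(benzyloxy)-2-hydroxyphenyl]-3-[4-(benzyloxy)-3-methoxyphenyl]prop-2-en-1-one F2. Oxidative cyclisation with H2O2 and NaOH in MeOH–THF at 0 °C should give 7-(benzyloxy)-2-[4-(benzyloxy)-3-methoxyphenyl]-3-hydroxy-4H-chromen-4-one F3, since a 2'-hydroxychalcone without a 6'-substituent favours the flavonol over the aurone. Hydrogenolysis (H2, Pd/C, THF–MeOH) would then give 10.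

2. Step 3. What may go wrong: electrophilic substitution of ring B para to the methoxy group competing with addition, or loss of HBr or Br2 from the tertiary bromo ether during isolation. Fallback: the oxidation would be delivered as oxygen, not as bromine, setting out from aurone bis-tosylate 4 and coming back at hemiketal 6. Dimethyldioxirane in acetone at rt should epoxidise the exocyclic alkene of 4 under neutral conditions to 3'-[3-methoxy-4-(tosyloxy)phenyl]-6-(tosyloxy)-3H-spiro[benzofuran-2,2'-oxiran]-3-one F4. Opening of the oxirane by bromide (HBr in AcOH, CH2Cl2, 0 °C) is expected at the secondary benzylic carbon, because the spiro ketal carbon is quaternary and flanked by the ketone; this gives 6. Compound 6 would be taken crude into the hydroxide conditions of step 4 and should continue through 7 and 8 to 9.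

3. Step 6. What may go wrong: incomplete sulfation of the hydrogen-bonded 3-OH, and acid-catalysed loss of sulfate during proton exchange and freeze-drying. Fallback: the sulfates would be introduced as neutral protected diesters, setting out from geraldol 10 and coming back at target 12. Treatment of 10 with 2,2,2-trichloroethyl chlorosulfate (ClS(=O)(=O)OCC(Cl)(Cl)Cl), Et3N and DMAP in THF should give geraldol 3,7,4'-tris(2,2,2-trichloroethyl sulfate) F5, which can be purified on silica and checked for complete substitution. Reductive removal of the trichloroethyl groups (Zn dust, HCO2NH4, MeOH, rt) would give the tris(ammonium) salt of geraldol 3,7,4'-tris-O-sulfate F6, and the same cold cation exchange (Dowex 50W, H+ form) would give 12.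

Further compounds
F1 | step 4 | 4-(benzyloxy)-3-methoxybenzaldehyde | COc1cc(C=O)ccc1OCc1ccccc1
F2 | step 4 | (E)-1-[4-(benzyloxy)-2-hydroxyphenyl]-3-[4-(benzyloxy)-3-methoxyphenyl]prop-2-en-1-one | COc1cc(/C=C/C(=O)c2ccc(OCc3ccccc3)cc2O)ccc1OCc1ccccc1
F3 | step 4 | 7-(benzyloxy)-2-[4-(benzyloxy)-3-methoxyphenyl]-3-hydroxy-4H-chromen-4-one | COc1cc(-c2oc3cc(OCc4ccccc4)ccc3c(=O)c2O)ccc1OCc1ccccc1
F4 | step 3 | 3'-[3-methoxy-4-(tosyloxy)phenyl]-6-(tosyloxy)-3H-spiro[benzofuran-2,2'-oxiran]-3-one, racemic, aryl cis to O1 on the oxirane | COc1cc(C2OC23Oc4cc(OS(=O)(=O)c5ccc(C)cc5)ccc4C3=O)ccc1OS(=O)(=O)c1ccc(C)cc1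
F5 | step 6 | geraldol 3,7,4'-tris(2,2,2-trichloroethyl sulfate) | COc1cc(-c2oc3cc(OS(=O)(=O)OCC(Cl)(Cl)Cl)ccc3c(=O)c2OS(=O)(=O)OCC(Cl)(Cl)Cl)ccc1OS(=O)(=O)OCC(Cl)(Cl)Cl
F6 | step 6 | tris(ammonium) salt of geraldol 3,7,4'-tris-O-sulfate | COc1cc(-c2oc3cc(OS(=O)(=O)[O-])ccc3c(=O)c2OS(=O)(=O)[O-])ccc1OS(=O)(=O)[O-].[NH4+].[NH4+].[NH4+]
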